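**Retrosynthetic overview**
- The C1'–C8' octamethylene segment of the target is treated as a masked 2,2'-bithiophene-5,5'-diyl. The last step is an exhaustive reductive desulfurisation that erases both thiophene rings.
- The bithienyl-pyrone acetate is cut into three pieces joined in one flask. These are C2-symmetric 2,2'-bithiophene as a double-ended linchpin, (S)-propylene oxide (C9'–C11' and the only stereocentre), and C2v-symmetric 2,6-dimethoxy-3,5-dimethyl-4-pyrone, which loses one OMe by addition–elimination.
- The dimethoxypyrone comes from carbonyl-O-methylation of 4-hydroxy-6-methoxy-3,5-dimethyl-2-pyrone. That comes from acid cyclisation of dimethyl 2,4-dimethyl-3-oxoglutarate, which comes from dimethyl acetonedicarboxylate and MeI.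
- Ring order: the pyrone is the only ring that is made (step 2). The two thiophene rings are bought and destroyed in step 5.

Assumption: a telescoped one-flask sequence with a single work-up counts as one step. The stereocentre in the given SMILES reads as (S).

**Step 1**
Reactants: 1 dimethyl 3-oxopentanedioate (dimethyl acetonedicarboxylate)
Product: 2 dimethyl 2,4-dimethyl-3-oxopentanedioate (dl/meso/enol mixture, stereochemistry irrelevant)
Conditions: MeI (2.2 equiv), K2CO3 (2.5 equiv), acetone, reflux
Reagents that add atoms: iodomethane, CI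
Why: This is a double C-alkylation of a bis-β-keto ester enolate, and after the first methylation the untouched CH2 is the more acidic and less hindered site, so the second methyl goes to the other flank (2,4- rather than 2,2-).

**Step 2**
Reactants: 2 dimethyl 2,4-dimethyl-3-oxopentanedioate
Product: 3 4-hydroxy-6-methoxy-3,5-dimethyl-2H-pyran-2-one
Conditions: conc. H2SO4 / 20% oleum (as medium), 0 °C → rt; pour onto ice
Reagents that add atoms: none
Why: This is an acid-mediated cyclocondensation (intramolecular O-acylation) in which one ester is ionised in the strong acid and captured by the carbonyl oxygen of the other, enol-conjugated ester, and loss of MeOH gives the conjugated 2-pyrone as the thermodynamic sink.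

**Step 3**
Reactants: 3 4-hydroxy-6-methoxy-3,5-dimethyl-2H-pyran-2-one
Product: 5 2,6-dimethoxy-3,5-dimethyl-4H-pyran-4-one, via pyrylium triflate 4 (not isolated)
Conditions: MeOTf (1.2 equiv), CH2Cl2, 0 °C → rt; then sat. aq NaHCO3
Reagents that add atoms: methyl trifluoromethanesulfonate, COS(=O)(=O)C(F)(F)F
Why: This is the α-pyrone → α-methoxy-γ-pyrone transposition by hard O-methylation, in which the neutral hydroxypyrone is methylated at its most basic site (the lactone carbonyl oxygen) to give the aromatic trioxygenated pyrylium 4, and bicarbonate removes the 4-OH proton to give the symmetric γ-pyrone.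

**Step 4**
Reactants: 6 2,2'-bithiophene; 7 (S)-propylene oxide [(2S)-2-methyloxirane]; 5 2,6-dimethoxy-3,5-dimethyl-4H-pyran-4-one
Product: 12 (2S)-1-[5'-(6-methoxy-3,5-dimethyl-4-oxo-4H-pyran-2-yl)-2,2'-bithiophen-5-yl]propan-2-yl acetate, via 5-lithio-2,2'-bithiophene 8 (not isolated), via lithium alkoxide 9 (not isolated), via C,O-dilithio species 10 (not isolated), via pyrone lithium alkoxide 11 (not isolated)
Conditions: 6, n-BuLi (1.0 equiv), THF, −78 °C; 7 (1.0 equiv), −78 °C → rt; n-BuLi (1.05 equiv), −78 → −20 °C; cannulate into 5 (1.1 equiv), THF, −78 → −40 °C; Ac2O (3 equiv), −40 °C → rt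
Reagents that add atoms: acetic anhydride, CC(=O)OC(C)=O; n-butyllithium, [Li]CCCC (lithium only, in the unisolated intermediates 8–11)
Why: Proposed new method: each event is a known reaction type (thiophene α-lithiation, SN2 opening of a terminal epoxide, conjugate addition–elimination on a γ-pyrone, O-acylation), but telescoping them through an unprotected alkoxide/aryllithium dianion is untested; one equivalent of n-BuLi differentiates the two equivalent α-positions of 6, attack of 8 on the unsubstituted CH2 of 7 leaves the C–O stereocentre untouched so (S)-7 gives the (S)-alkoxide 9, the remaining thiophene α-H is the only acidic C–H left for the second lithiation, the thienyl carbanion of 10 adds to C2 of 5 (C4=O is a doubly vinylogous carbonate shielded by two methyls) and the enolate expels LiOMe to restore the pyrone and break the C2v symmetry of 5, and the much less nucleophilic lithium alkoxide is then trapped by Ac2O; the closest known reaction type is the desymmetrising addition–elimination of carbanions to 2,6-dimethoxy-γ-pyrones.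

**Step 5**
Reactants: 12 (2S)-1-[5'-(6-methoxy-3,5-dimethyl-4-oxo-4H-pyran-2-yl)-2,2'-bithiophen-5-yl]propan-2-yl acetate
Product: 13 (2S)-11-(6-methoxy-3,5-dimethyl-4-oxo-4H-pyran-2-yl)undecan-2-yl acetate (target)
Conditions: Raney Ni (W-2, washed to neutrality, ca. 15 wt equiv), H2 (1 atm), THF, 40 °C
Reagents that add atoms: none
Why: This is a Raney-nickel reductive desulfurisation (the classical thiophene chain-extension tactic) in which all four C–S bonds are cleaved and the resulting dienes saturated, so the flat C8 bithiophene becomes (CH2)8, while the tetrasubstituted, donor-stabilised pyrone C=C bonds resist mild hydrogenation and the acetate blocks Ni-mediated dehydrogenation/rehydrogenation of the carbinol, so the (S) centre is kept.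

**Compound list**
1 | dimethyl 3-oxopentanedioate | COC(=O)CC(=O)CC(=O)OC | starting material
2 | dimethyl 2,4-dimethyl-3-oxopentanedioate | COC(=O)C(C)C(=O)C(C)C(=O)OC | intermediate
3 | 4-hydroxy-6-methoxy-3,5-dimethyl-2H-pyran-2-one | COc1oc(=O)c(C)c(O)c1C | intermediate
4 | 4-hydroxy-2,6-dimethoxy-3,5-dimethylpyrylium triflate (not isolated) | COc1[o+]c(OC)c(C)c(O)c1C.[O-]S(=O)(=O)C(F)(F)F | intermediate
5 | 2,6-dimethoxy-3,5-dimethyl-4H-pyran-4-one | COc1oc(OC)c(C)c(=O)c1C | intermediate
6 | 2,2'-bithiophene | c1csc(c1)-c1cccs1 | starting material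
7 | (S)-propylene oxide | C[C@H]1CO1 | starting material
8 | 5-lithio-2,2'-bithiophene (not isolated) | [Li]c1ccc(s1)-c1cccs1 | intermediate
9 | lithium (2S)-1-(2,2'-bithiophen-5-yl)propan-2-olate (not isolated) | C[C@H](O[Li])Cc1ccc(s1)-c1cccs1 | intermediate
10 | lithium (2S)-1-(5'-lithio-2,2'-bithiophen-5-yl)propan-2-olate (not isolated) | C[C@H](O[Li])Cc1ccc(s1)-c1ccc([Li])s1 | intermediate
11 | lithium (2S)-1-[5'-(6-methoxy-3,5-dimethyl-4-oxo-4H-pyran-2-yl)-2,2'-bithiophen-5-yl]propan-2-olate (not isolated) | C[C@H](O[Li])Cc1ccc(s1)-c1ccc(s1)-c1oc(OC)c(C)c(=O)c1C | intermediate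
12 | (2S)-1-[5'-(6-methoxy-3,5-dimethyl-4-oxo-4H-pyran-2-yl)-2,2'-bithiophen-5-yl]propan-2-yl acetate | C[C@H](OC(C)=O)Cc1ccc(s1)-c1ccc(s1)-c1oc(OC)c(C)c(=O)c1C | intermediate
13 | (2S)-11-(6-methoxy-3,5-dimethyl-4-oxo-4H-pyran-2-yl)undecan-2-yl acetate | COc1oc(CCCCCCCCC[C@H](C)OC(C)=O)c(C)c(=O)c1C | target

**Total step count:** 5. **Longest linear sequence:** 5 (1 → 2 → 3 → 5 → 12 → 13). Compounds 6 and 7 enter step 4 directly from the bottle.

**Three steps most likely to fail**

**Step 4 (one-flask double desymmetrisation).**
- The risks are imperfect mono-lithiation statistics, alkoxide/methoxide exchange on the pyrone, 1,2-addition and double substitution.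
- The fallback sets out from 5 and from 10 and comes back at 12. It replaces the hard carbanion by a neutral Pd/Cu cross-coupling.
- Pyrone 5 is desymmetrised with one equivalent of NaSMe (THF, −20 °C). This soft nucleophile can only add in the 1,4 sense, and it gives 2-methoxy-3,5-dimethyl-6-(methylsulfanyl)-4H-pyran-4-one F1.
- Separately, 10 is generated from 6 and 7 as in step 4 and quenched at carbon with Bu3SnCl (−78 °C). This gives lithium (2S)-1-[5'-(tributylstannyl)-2,2'-bithiophen-5-yl]propan-2-olate F2.
- F2 is acetylated in the same flask with Ac2O to give (2S)-1-[5'-(tributylstannyl)-2,2'-bithiophen-5-yl]propan-2-yl acetate F3. F3 can be purified away from the statistical by-products.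
- Liebeskind–Srogl coupling of F1 with F3 (Pd2(dba)3, tri(2-furyl)phosphine, CuTC, THF, 50 °C) gives 12.

**Step 5 (desulfurisation next to the methoxypyrone).**
- The risks are partial reduction or solvolysis of the pyrone, residual olefins on sulfur-poisoned nickel, and double-bond migration towards the acetate.
- The fallback sets out from 10 and comes back at 13. It moves the nickel step to a stage where no pyrone exists and then builds the ring on the saturated chain.
- Compound 10 is quenched with CO2 and acidified to give 5'-[(2S)-2-hydroxypropyl]-2,2'-bithiophene-5-carboxylic acid F4.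
- Acetylation (Ac2O, pyridine) gives 5'-[(2S)-2-acetoxypropyl]-2,2'-bithiophene-5-carboxylic acid F5.
- Raney Ni/H2 on the sodium salt of F5 (NaHCO3, aq THF, rt) is a classically reliable substrate class. It gives (11S)-11-acetoxydodecanoic acid F6.
- CDI converts F6 into (2S)-12-(imidazol-1-yl)-12-oxododecan-2-yl acetate F7.
- F7 acylates the dianion of methyl 2-methyl-3-oxopentanoate (NaH, then n-BuLi, THF, −78 °C) at its γ-carbon. The product is methyl (15S)-15-acetoxy-2,4-dimethyl-3,5-dioxohexadecanoate F8.
- DBU (toluene, 70 °C) lactonises F8 to (2S)-11-(4-hydroxy-3,5-dimethyl-2-oxo-2H-pyran-6-yl)undecan-2-yl acetate F9.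
- MeOTf followed by a NaHCO3 wash converts F9 into 13.

**Step 2 (strong-acid cyclisation to a hydrolytically sensitive 6-methoxy-2-pyrone).**
- The risks are hydrolysis and decarboxylation on quench and incomplete ring closure.
- The fallback sets out from 2 and comes back at 3. It closes the ring through an acyl chloride/acylketene instead of a protonated ester.
- One equivalent of KOH in MeOH at 0 °C cleaves one of the two equivalent esters. This gives 5-methoxy-2,4-dimethyl-3,5-dioxopentanoic acid F10.
- (COCl)2 with catalytic DMF (CH2Cl2, 0 °C) gives methyl 5-chloro-2,4-dimethyl-3,5-dioxopentanoate F11.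
- F11 loses HCl and closes through the ester carbonyl oxygen (acylketene oxa-6π cyclisation) to give 3.

**Further compounds**
F1 | step 4 | 2-methoxy-3,5-dimethyl-6-(methylsulfanyl)-4H-pyran-4-one | COc1oc(SC)c(C)c(=O)c1C
F2 | step 4 | lithium (2S)-1-[5'-(tributylstannyl)-2,2'-bithiophen-5-yl]propan-2-olate | C[C@H](O[Li])Cc1ccc(s1)-c1ccc(s1)[Sn](CCCC)(CCCC)CCCC
F3 | step 4 | (2S)-1-[5'-(tributylstannyl)-2,2'-bithiophen-5-yl]propan-2-yl acetate | C[C@H](OC(C)=O)Cc1ccc(s1)-c1ccc(s1)[Sn](CCCC)(CCCC)CCCC
F4 | step 5 | 5'-[(2S)-2-hydroxypropyl]-2,2'-bithiophene-5-carboxylic acid | C[C@H](O)Cc1ccc(s1)-c1ccc(s1)C(O)=O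
F5 | step 5 | 5'-[(2S)-2-acetoxypropyl]-2,2'-bithiophene-5-carboxylic acid | C[C@H](OC(C)=O)Cc1ccc(s1)-c1ccc(s1)C(O)=O
F6 | step 5 | (11S)-11-acetoxydodecanoic acid | C[C@H](OC(C)=O)CCCCCCCCCC(O)=O
F7 | step 5 | (2S)-12-(imidazol-1-yl)-12-oxododecan-2-yl acetate | C[C@H](OC(C)=O)CCCCCCCCCC(=O)n1ccnc1
F8 | step 5 | methyl (15S)-15-acetoxy-2,4-dimethyl-3,5-dioxohexadecanoate | COC(=O)C(C)C(=O)C(C)C(=O)CCCCCCCCC[C@H](C)OC(C)=O
F9 | step 5 | (2S)-11-(4-hydroxy-3,5-dimethyl-2-oxo-2H-pyran-6-yl)undecan-2-yl acetate | Cc1c(O)c(C)c(=O)oc1CCCCCCCCC[C@H](C)OC(C)=O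
F10 | step 2 | 5-methoxy-2,4-dimethyl-3,5-dioxopentanoic acid | COC(=O)C(C)C(=O)C(C)C(O)=O
F11 | step 2 | methyl 5-chloro-2,4-dimethyl-3,5-dioxopentanoate | COC(=O)C(C)C(=O)C(C)C(Cl)=O
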